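The butenolide ring (O1, C2=O, C3–OH, C4–aryl, C5) is cut at C3–C4. Because the quaternary C5 carries a methyl ester and is also bonded to C4, C4 and that ester are traced back to the two identical esters of an acyloxymalonate. The precursor 11 is thus prochiral: a dimethyl 2-benzyl-2-(MOM-glycoloyloxy)malonate. A chiral lithium amide makes the glycolate enolate, which closes onto one of the enantiotopic esters and so forms the C3–C4 bond, the lactone ring and the C5 stereocentre in one operation. The tetronic acid 13 then offers its C4–OH for triflation and Suzuki arylation; one acid step removes all MOM groups.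

Key step: step 8

Remark 1: ring positions follow lactone numbering (O1, C2 = lactone carbonyl, C3, C4, C5 = quaternary carbon), also in compound names; C5 is S in the target and in 13, 14 and 19.
Remark 2: the sense of induction of the chiral base in step 8 cannot be predicted with confidence; the enantiomer used is the one that the first experiment shows to lead to (S)-13.
Remark 3: the chiral tetramine of step 8 is treated as a reagent obtainable in both antipodes (from phenylglycine if not purchased).

Step 1
Reactants: 1 3-bromo-4-hydroxybenzaldehyde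
Product: 2 3-bromo-4-(methoxymethoxy)benzaldehyde
Conditions: MOMCl, i-Pr2NEt, CH2Cl2, 0 °C to rt
Reagents that add atoms: chloromethyl methyl ether, COCCl
Why: O-alkylation of the phenol with MOMCl under amine base (acetal protection) is routine, and neither the aldehyde nor the aryl bromide reacts.

Step 2
Reactants: 2 3-bromo-4-(methoxymethoxy)benzaldehyde
Product: 3 4-(methoxymethoxy)-3-(3-methylbut-2-en-1-yl)benzaldehyde
Conditions: Pd(PPh3)4 (5 mol%), tributyl(3-methylbut-2-en-1-yl)stannane, DMF, 90 °C
Reagents that add atoms: tributyl(3-methylbut-2-en-1-yl)stannane, CCCC[Sn](CCCC)(CCCC)CC=C(C)C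
Why: Stille coupling, in which the C–Br bond para to the formyl group adds readily to zerovalent palladium and reductive elimination at the unsubstituted allyl terminus should give the linear prenyl arene under neutral conditions that spare aldehyde and acetal.

Step 3
Reactants: 3 4-(methoxymethoxy)-3-(3-methylbut-2-en-1-yl)benzaldehyde
Product: 4 [4-(methoxymethoxy)-3-(3-methylbut-2-en-1-yl)phenyl]methanol
Conditions: NaBH4, MeOH, 0 °C
Reagents that add atoms: none
Why: Borohydride reduction of the aldehyde to the benzylic alcohol leaves the trisubstituted alkene and the MOM ether untouched.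

Step 4
Reactants: 4 [4-(methoxymethoxy)-3-(3-methylbut-2-en-1-yl)phenyl]methanol
Product: 5 4-(bromomethyl)-1-(methoxymethoxy)-2-(3-methylbut-2-en-1-yl)benzene
Conditions: CBr4, PPh3, 2,6-lutidine, CH2Cl2, 0 °C; used at once
Reagents that add atoms: carbon tetrabromide, BrC(Br)(Br)Br
Why: Appel bromination converts the primary benzylic alcohol into the bromide under buffered, non-acidic conditions that keep the acetal and the alkene intact.

Step 5
Reactants: 6 methyl glycolate (methyl 2-hydroxyacetate)
Product: 7 methyl 2-(methoxymethoxy)acetate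
Conditions: MOMCl, i-Pr2NEt, CH2Cl2, 0 °C to rt
Reagents that add atoms: chloromethyl methyl ether, COCCl
Why: O-alkylation of the primary alcohol with MOMCl (acetal protection) installs the ether that later masks the C3 oxygen and can chelate lithium in the key step.

Step 6
Reactants: 7 methyl 2-(methoxymethoxy)acetate; 8 dimethyl 2-bromomalonate
Product: 10 dimethyl 2-{[2-(methoxymethoxy)acetyl]oxy}malonate, via potassium 2-(methoxymethoxy)acetate 9 (not isolated)
Conditions: KOH (1.0 equiv), MeOH, rt; evaporate; then 8, DMF, 0 °C to rt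
Reagents that add atoms: potassium hydroxide, [K+].[OH-]
Why: Saponification with exactly one equivalent of hydroxide gives the carboxylate, which displaces bromide from the doubly activated carbon of the bromomalonate in an SN2 O-alkylation, the standard entry to acyloxymalonates.

Step 7
Reactants: 10 dimethyl 2-{[2-(methoxymethoxy)acetyl]oxy}malonate; 5 4-(bromomethyl)-1-(methoxymethoxy)-2-(3-methylbut-2-en-1-yl)benzene
Product: 11 dimethyl 2-{[4-(methoxymethoxy)-3-(3-methylbut-2-en-1-yl)phenyl]methyl}-2-{[2-(methoxymethoxy)acetyl]oxy}malonate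
Conditions: Cs2CO3, DMF, 0 °C to rt
Reagents that add atoms: none
Why: Malonic ester C-alkylation, in which carbonate deprotonates only the acidic malonate C–H (not the glycolate CH2, so no premature ring closure) and the soft anion attacks the benzylic bromide at carbon to create the prochiral quaternary centre.

Step 8
Reactants: 11 dimethyl 2-{[4-(methoxymethoxy)-3-(3-methylbut-2-en-1-yl)phenyl]methyl}-2-{[2-(methoxymethoxy)acetyl]oxy}malonate
Product: 13 methyl (5S)-4-hydroxy-3-(methoxymethoxy)-5-{[4-(methoxymethoxy)-3-(3-methylbut-2-en-1-yl)phenyl]methyl}-2-oxo-2,5-dihydrofuran-5-carboxylate, via chelated lithium enolate 12 (not isolated)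
Conditions: C2-symmetric N,N′-bis(1-phenyl-2-piperidin-1-ylethyl)propane-1,3-diamine (1.3 equiv; whichever enantiomer gives (S)-13), n-BuLi (2.6 equiv), THF, 0 °C; then 11 (dilute), −78 to −40 °C; 1 M aq. HCl, 0 °C
Reagents that add atoms: none
Why: Proposed new method: the chiral dilithium diamide removes a proton from the glycolate CH2, the only enolisable position, to give lithium enolate 12, held in a mixed aggregate with the chiral amide and fixed by chelation of lithium to the MOM oxygen; C3 then adds to one methoxycarbonyl carbon, methoxide leaves, and the tetronic acid formed is converted at once into its lithium salt, so the ring cannot reopen. The closest known reaction types are the racemic Dieckmann (intramolecular Claisen) closure of α-(alkoxyacetoxy) esters to 3-alkoxytetronic acids with achiral lithium amides, and the enantioselective aldol and alkylation reactions of achiral lithium enolates carried in chiral lithium amide aggregates; new is their combination to tell two enantiotopic ester groups apart. The one ring formed (O1–C2–C3–C4–C5) closes 5-exo-trig at the ester carbonyl (5-enolendo in enolate terms, the mode by which α-acyloxy esters are known to give tetronic acids), after rotation about O1–C2 into the lactone-like conformation. The stereocentre C5 is set under reagent control: (S)-13 requires attack on the pro-R ester, and the chiral amide in the aggregate should decide which ester carbonyl can bind the second lithium and face C3 while the benzyl group points away from the ligand. The selectivity needed is enantiotopic-group selectivity; the substrate supplies only the preconditions, namely a single enolisable site, a chelating OMOM group and the size difference between benzyl and the spectator ester, while chemoselectivity is no issue because both closures give the same constitution.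

Step 9
Reactants: 13 methyl (5S)-4-hydroxy-3-(methoxymethoxy)-5-{[4-(methoxymethoxy)-3-(3-methylbut-2-en-1-yl)phenyl]methyl}-2-oxo-2,5-dihydrofuran-5-carboxylate
Product: 14 methyl (5S)-3-(methoxymethoxy)-5-{[4-(methoxymethoxy)-3-(3-methylbut-2-en-1-yl)phenyl]methyl}-2-oxo-4-{[(trifluoromethyl)sulfonyl]oxy}-2,5-dihydrofuran-5-carboxylate
Conditions: Tf2O, i-Pr2NEt, CH2Cl2, −78 °C
Reagents that add atoms: trifluoromethanesulfonic anhydride, O=S(=O)(OS(=O)(=O)C(F)(F)F)C(F)(F)F
Why: Enol triflate formation, in which the tetronate is sulfonylated on the C4 oxygen (C3 is blocked by OMOM) and the quaternary C5 cannot epimerise.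

Step 10
Reactants: 15 3-bromocatechol (3-bromobenzene-1,2-diol)
Product: 16 1-bromo-2,3-bis(methoxymethoxy)benzene
Conditions: MOMCl (3 equiv), i-Pr2NEt, CH2Cl2, 0 °C to rt
Reagents that add atoms: chloromethyl methyl ether, COCCl
Why: Double O-alkylation of the catechol with MOMCl (acetal protection) gives base-stable ethers that match those of the other fragment.

Step 11
Reactants: 16 1-bromo-2,3-bis(methoxymethoxy)benzene
Product: 17 2-[3-bromo-4,5-bis(methoxymethoxy)phenyl]-4,4,5,5-tetramethyl-1,3,2-dioxaborolane
Conditions: [Ir(OMe)(cod)]2 (1.5 mol%), 4,4′-di-tert-butyl-2,2′-bipyridine (3 mol%), B2pin2, THF, 70 °C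
Reagents that add atoms: bis(pinacolato)diboron, CC1(C)OB(OC1(C)C)B1OC(C)(C)C(C)(C)O1
Why: Iridium-catalysed aromatic C–H borylation is sterically controlled, so of the three ring hydrogens only the one without an ortho substituent (meta to Br and to OMOM) should react, and the C–Br bond is tolerated.

Step 12
Reactants: 17 2-[3-bromo-4,5-bis(methoxymethoxy)phenyl]-4,4,5,5-tetramethyl-1,3,2-dioxaborolane
Product: 18 2-[3,4-bis(methoxymethoxy)-5-(3-methylbut-2-en-1-yl)phenyl]-4,4,5,5-tetramethyl-1,3,2-dioxaborolane
Conditions: Pd(PPh3)4 (5 mol%), tributyl(3-methylbut-2-en-1-yl)stannane, DMF, 100 °C, no base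
Reagents that add atoms: tributyl(3-methylbut-2-en-1-yl)stannane, CCCC[Sn](CCCC)(CCCC)CC=C(C)C
Why: Stille coupling at the C–Br bond; without base the boronic ester does not transmetalate to palladium, so it survives while the prenyl group is transferred from tin as in step 2.

Step 13
Reactants: 14 methyl (5S)-3-(methoxymethoxy)-5-{[4-(methoxymethoxy)-3-(3-methylbut-2-en-1-yl)phenyl]methyl}-2-oxo-4-{[(trifluoromethyl)sulfonyl]oxy}-2,5-dihydrofuran-5-carboxylate; 18 2-[3,4-bis(methoxymethoxy)-5-(3-methylbut-2-en-1-yl)phenyl]-4,4,5,5-tetramethyl-1,3,2-dioxaborolane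
Product: 19 methyl (5S)-4-[3,4-bis(methoxymethoxy)-5-(3-methylbut-2-en-1-yl)phenyl]-3-(methoxymethoxy)-5-{[4-(methoxymethoxy)-3-(3-methylbut-2-en-1-yl)phenyl]methyl}-2-oxo-2,5-dihydrofuran-5-carboxylate
Conditions: Pd(OAc)2 (5 mol%), SPhos (10 mol%), K3PO4, toluene/H2O (10:1), 60 °C
Reagents that add atoms: none
Why: Suzuki–Miyaura coupling of the electron-poor enol triflate with a boronate free of ortho substituents, helped at the crowded C4 by a bulky dialkylbiarylphosphine, should form the C4–aryl bond without touching C5, the ester or the alkenes.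

Step 14
Reactants: 19 methyl (5S)-4-[3,4-bis(methoxymethoxy)-5-(3-methylbut-2-en-1-yl)phenyl]-3-(methoxymethoxy)-5-{[4-(methoxymethoxy)-3-(3-methylbut-2-en-1-yl)phenyl]methyl}-2-oxo-2,5-dihydrofuran-5-carboxylate
Product: 20 methyl (5S)-4-[3,4-dihydroxy-5-(3-methylbut-2-en-1-yl)phenyl]-3-hydroxy-5-{[4-hydroxy-3-(3-methylbut-2-en-1-yl)phenyl]methyl}-2-oxo-2,5-dihydrofuran-5-carboxylate (CNP0460191.1)
Conditions: 3 M aq. HCl/MeOH (degassed), rt
Reagents that add atoms: none
Why: Acid-catalysed methanolysis of the four MOM acetals (three aryl, one enol) is routine; methanol keeps the methyl ester unchanged, dilute acid at room temperature should be too mild to cyclise the o-prenylphenols, and C5 has no path to racemise.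

Compound list
1 | 3-bromo-4-hydroxybenzaldehyde | O=Cc1ccc(O)c(Br)c1 | starting material
2 | 3-bromo-4-(methoxymethoxy)benzaldehyde | O=Cc1ccc(OCOC)c(Br)c1 | intermediate
3 | 4-(methoxymethoxy)-3-(3-methylbut-2-en-1-yl)benzaldehyde | O=Cc1ccc(OCOC)c(CC=C(C)C)c1 | intermediate
4 | [4-(methoxymethoxy)-3-(3-methylbut-2-en-1-yl)phenyl]methanol | OCc1ccc(OCOC)c(CC=C(C)C)c1 | intermediate
5 | 4-(bromomethyl)-1-(methoxymethoxy)-2-(3-methylbut-2-en-1-yl)benzene | BrCc1ccc(OCOC)c(CC=C(C)C)c1 | intermediate
6 | methyl glycolate | COC(=O)CO | starting material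
7 | methyl 2-(methoxymethoxy)acetate | COCOCC(=O)OC | intermediate
8 | dimethyl 2-bromomalonate | COC(=O)C(Br)C(=O)OC | starting material
9 | potassium 2-(methoxymethoxy)acetate (formed in the flask) | [K+].[O-]C(=O)COCOC | intermediate
10 | dimethyl 2-{[2-(methoxymethoxy)acetyl]oxy}malonate | COCOCC(=O)OC(C(=O)OC)C(=O)OC | intermediate
11 | dimethyl 2-{[4-(methoxymethoxy)-3-(3-methylbut-2-en-1-yl)phenyl]methyl}-2-{[2-(methoxymethoxy)acetyl]oxy}malonate | COCOCC(=O)OC(Cc1ccc(OCOC)c(CC=C(C)C)c1)(C(=O)OC)C(=O)OC | intermediate
12 | lithium enolate of 11 at the glycolate CH2, lithium chelated by the MOM oxygen (formed in the flask) | [Li+].COCOC=C([O-])OC(Cc1ccc(OCOC)c(CC=C(C)C)c1)(C(=O)OC)C(=O)OC | intermediate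
13 | methyl (5S)-4-hydroxy-3-(methoxymethoxy)-5-{[4-(methoxymethoxy)-3-(3-methylbut-2-en-1-yl)phenyl]methyl}-2-oxo-2,5-dihydrofuran-5-carboxylate | COC(=O)[C@@]1(Cc2ccc(OCOC)c(CC=C(C)C)c2)OC(=O)C(OCOC)=C1O | intermediate
14 | methyl (5S)-3-(methoxymethoxy)-5-{[4-(methoxymethoxy)-3-(3-methylbut-2-en-1-yl)phenyl]methyl}-2-oxo-4-{[(trifluoromethyl)sulfonyl]oxy}-2,5-dihydrofuran-5-carboxylate | COC(=O)[C@@]1(Cc2ccc(OCOC)c(CC=C(C)C)c2)OC(=O)C(OCOC)=C1OS(=O)(=O)C(F)(F)F | intermediate
15 | 3-bromocatechol (3-bromobenzene-1,2-diol) | Oc1cccc(Br)c1O | starting material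
16 | 1-bromo-2,3-bis(methoxymethoxy)benzene | COCOc1cccc(Br)c1OCOC | intermediate
17 | 2-[3-bromo-4,5-bis(methoxymethoxy)phenyl]-4,4,5,5-tetramethyl-1,3,2-dioxaborolane | COCOc1cc(B2OC(C)(C)C(C)(C)O2)cc(Br)c1OCOC | intermediate
18 | 2-[3,4-bis(methoxymethoxy)-5-(3-methylbut-2-en-1-yl)phenyl]-4,4,5,5-tetramethyl-1,3,2-dioxaborolane | COCOc1cc(B2OC(C)(C)C(C)(C)O2)cc(CC=C(C)C)c1OCOC | intermediate
19 | methyl (5S)-4-[3,4-bis(methoxymethoxy)-5-(3-methylbut-2-en-1-yl)phenyl]-3-(methoxymethoxy)-5-{[4-(methoxymethoxy)-3-(3-methylbut-2-en-1-yl)phenyl]methyl}-2-oxo-2,5-dihydrofuran-5-carboxylate | COC(=O)[C@@]1(Cc2ccc(OCOC)c(CC=C(C)C)c2)OC(=O)C(OCOC)=C1c1cc(OCOC)c(OCOC)c(CC=C(C)C)c1 | intermediate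
20 | methyl (5S)-4-[3,4-dihydroxy-5-(3-methylbut-2-en-1-yl)phenyl]-3-hydroxy-5-{[4-hydroxy-3-(3-methylbut-2-en-1-yl)phenyl]methyl}-2-oxo-2,5-dihydrofuran-5-carboxylate (CNP0460191.1) | COC(=O)[C@@]1(Cc2ccc(O)c(CC=C(C)C)c2)OC(=O)C(O)=C1c1cc(O)c(O)c(CC=C(C)C)c1 | target

Total step count: 14 steps.
Longest linear sequence: 9 steps (steps 1, 2, 3, 4, 7, 8, 9, 13, 14).

Steps most likely to fail

Step 8. The two enantiotopic ester groups may be discriminated poorly, for instance because part of the enolate closes outside the chiral aggregate, so that the ring forms but with low enantiomeric purity. The fallback uses known chemistry and sets out from 11. LiN(SiMe3)2 (2.2 equiv) in THF at −78 to 0 °C should effect the established racemic Dieckmann closure to the racemic tetronic acid F1. F1, a strong vinylogous acid, would be resolved classically through the 1-phenylethylammonium salt of the (S)-acid F2, obtained by salt formation with 1-phenylethylamine and fractional crystallisation (the amine is taken as the enantiomer whose pairing with the (S)-acid proves to be the less soluble one). Cold dilute acid would then liberate 13, where the route is rejoined.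

Step 13. The triflyl group may be lost by attack of the aqueous base at sulfur, and transmetalation at the crowded C4–palladium intermediate may be slow, so that 14 reverts to the tetronic acid before the biaryl-type bond forms. The fallback sets out from 13: TsCl and i-Pr2NEt in CH2Cl2 should give the C4 tosylate F3, a sulfonate that withstands aqueous base. Its coupling with 18 under Pd(OAc)2/XPhos and K3PO4 in THF/H2O at 60 °C, a coupling known for tetronic acid tosylates, would rejoin the route at 19.

Step 14. While the last MOM groups are still being cleaved, the Brønsted acid may promote cyclisation of the o-prenylphenols onto their alkenes (chroman formation) or addition of methanol to the prenyl groups. The fallback sets out from 19: Me3SiOTf with 2,2′-bipyridyl in MeCN at 0 °C should exchange each aryl and enol MOM ether for a trimethylsilyl ether without free acid, giving the tetrakis(trimethylsilyl) ether F4. Addition of water would hydrolyse the silyl ethers and deliver 20.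

Further compounds
F1 | step 8 | racemic methyl 4-hydroxy-3-(methoxymethoxy)-5-{[4-(methoxymethoxy)-3-(3-methylbut-2-en-1-yl)phenyl]methyl}-2-oxo-2,5-dihydrofuran-5-carboxylate | COC(=O)C1(Cc2ccc(OCOC)c(CC=C(C)C)c2)OC(=O)C(OCOC)=C1O
F2 | step 8 | 1-phenylethylammonium salt of the (S)-tetronic acid 13 (the structure does not show the hand of the amine) | CC([NH3+])c1ccccc1.COC(=O)[C@@]1(Cc2ccc(OCOC)c(CC=C(C)C)c2)OC(=O)C(OCOC)=C1[O-]
F3 | step 13 | methyl (5S)-3-(methoxymethoxy)-5-{[4-(methoxymethoxy)-3-(3-methylbut-2-en-1-yl)phenyl]methyl}-4-{[(4-methylphenyl)sulfonyl]oxy}-2-oxo-2,5-dihydrofuran-5-carboxylate | COC(=O)[C@@]1(Cc2ccc(OCOC)c(CC=C(C)C)c2)OC(=O)C(OCOC)=C1OS(=O)(=O)c1ccc(C)cc1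
F4 | step 14 | tetrakis(trimethylsilyl) ether of 20 (silyl groups on the three phenolic oxygens and on the C3 enol oxygen) | COC(=O)[C@@]1(Cc2ccc(O[Si](C)(C)C)c(CC=C(C)C)c2)OC(=O)C(O[Si](C)(C)C)=C1c1cc(O[Si](C)(C)C)c(O[Si](C)(C)C)c(CC=C(C)C)c1
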